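**Retrosynthetic overview**
1. Presumed biogenesis: the tail isoprene unit of a geranylfarnesyl chain is oxidised to a (Z)-2-methyl-4-oxo-2-enoic acid. This closes to its lactol and loses water to give the Z-ylidene butenolide. The last step copies this ring closure.
2. The seco-acid is cut at its CH2–C(=O) bond into a C20 primary Grignard reagent and citraconic anhydride, an isoprene unit already at the right oxidation level. Addition, ring closure and dehydration run in one flask.
3. The C20 piece is cut at the furyl-CH2–CH2(allyl) bond into furan-3-ylmethylmagnesium chloride and a farnesyl acetate that brings both E-alkenes.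
4. The only stereocentre comes from hydroxylation of the terminal E-methyl group of farnesyl acetate, followed by OH-directed asymmetric hydrogenation.
5. Ring order: the furan is carried in ready-made from 3-furanmethanol. The butenolide is the only ring built, and it is built last.

Assumption: isomerically pure (2E,6E)-farnesyl acetate is purchased. The SMILES is read as S at the methyl-bearing carbon, Z at the exocyclic alkene and E at both chain alkenes.

**Step 1**
Reactants: 1 (2E,6E)-farnesyl acetate
Product: 2 (2E,6E,10E)-12-hydroxy-3,7,11-trimethyldodeca-2,6,10-trien-1-yl acetate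
Conditions: SeO2 (0.1 equiv), t-BuOOH (3 equiv), salicylic acid (0.1 equiv), CH2Cl2, 0 °C → rt
Reagents that add atoms: tert-butyl hydroperoxide, CC(C)(C)OO (source of the new oxygen atom, passed on through SeO2, O=[Se]=O)
Why: Catalytic SeO2 allylic hydroxylation (ene reaction then [2,3]-sigmatropic shift, Riley type) attacks the electron-rich terminal isopropylidene group and gives only the E-CH2OH, because the alkene next to the acetate is deactivated; no stereocentre is formed.

**Step 2**
Reactants: 2 (2E,6E,10E)-12-hydroxy-3,7,11-trimethyldodeca-2,6,10-trien-1-yl acetate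
Product: 3 (2E,6E,11S)-12-hydroxy-3,7,11-trimethyldodeca-2,6-dien-1-yl acetate
Conditions: H2 (100 atm), Ru(OAc)2[(S)-BINAP] (0.5 mol %), MeOH, 25 °C
Reagents that add atoms: none
Why: In this hydroxyl-directed Noyori asymmetric hydrogenation only the alkene that can bind ruthenium through its free allylic OH is reduced, and the (S)-BINAP complex adds H2 to the same alkene face relative to CH2OH as in geraniol → (R)-citronellol and tiglic acid → (S)-2-methylbutanoic acid, which here sets the (S)-methyl stereocentre and leaves the allylic acetate and the isolated alkene untouched.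

**Step 3**
Reactants: 4 3-furanmethanol
Product: 5 3-(chloromethyl)furan
Conditions: SOCl2, pyridine, Et2O, 0 °C
Reagents that add atoms: thionyl chloride, ClS(Cl)=O
Why: This is a chlorodehydroxylation through the chlorosulfite, with pyridine taking up HCl so that the acid-sensitive furan survives.

**Step 4**
Reactants: 3 (2E,6E,11S)-12-hydroxy-3,7,11-trimethyldodeca-2,6-dien-1-yl acetate; 5 3-(chloromethyl)furan
Product: 7 (2S,6E,10E)-13-(furan-3-yl)-2,6,10-trimethyltrideca-6,10-dien-1-ol, via furan-3-ylmethylmagnesium chloride 6 (not isolated)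
Conditions: 5 (3 equiv), Mg, THF, 0 °C → rt; then 3, Li2CuCl4 (5 mol %), THF, −78 → 0 °C
Reagents that add atoms: 3-(chloromethyl)furan 5, ClCc1ccoc1 (delivers the furan-3-ylmethyl group through 6)
Why: In this copper-catalysed Grignard allylic substitution (Kochi–Schlosser type, the coupling used for dendrolasin) the first equivalent of 6 only deprotonates the OH, and with excess Grignard reagent in THF the cuprate displaces the primary allylic acetate at the α-carbon (SN2, not SN2′) with retention of the E-alkene and no effect on the remote stereocentre.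

**Step 5**
Reactants: 7 (2S,6E,10E)-13-(furan-3-yl)-2,6,10-trimethyltrideca-6,10-dien-1-ol
Product: 8 3-[(3E,7E,12S)-13-bromo-4,8,12-trimethyltrideca-3,7-dien-1-yl]furan
Conditions: CBr4, PPh3, CH2Cl2, 0 °C
Reagents that add atoms: carbon tetrabromide, BrC(Br)(Br)Br
Why: The Appel reaction converts the primary alcohol to the bromide under neutral conditions that spare the furan and alkenes, and substitution at the CH2 group leaves the neighbouring stereocentre intact.

**Step 6**
Reactants: 8 3-[(3E,7E,12S)-13-bromo-4,8,12-trimethyltrideca-3,7-dien-1-yl]furan; 9 citraconic anhydride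
Product: 13 (5Z)-5-[(2S,6E,10E)-13-(furan-3-yl)-2,6,10-trimethyltrideca-6,10-dien-1-ylidene]-3-methylfuran-2(5H)-one (target), via alkylmagnesium bromide 10 (not isolated), via seco-acid magnesium salt 11 (not isolated), via lactol mesylate 12 (not isolated)
Conditions: Mg, THF, 45 °C; cannulate into 9 (2 equiv), THF, −78 °C, 1 h; then Et3N (6 equiv), MsCl (3 equiv), −78 → 0 °C
Reagents that add atoms: citraconic anhydride 9, CC1=CC(=O)OC1=O
Why: Proposed new method: the β-branched primary Grignard reagent 10 adds once (1,2-addition to a cyclic anhydride, the known route from dialkylmaleic anhydrides to 5-alkyl-5-hydroxybutenolides) to the sterically open carbonyl of excess 9, the one flanked by the vinylic C–H and remote from the methyl group and the site bulky nucleophiles such as amines and stabilised ylides are expected to prefer, which opens the anhydride to the (Z)-4-oxo-2-enoate 11, the open-chain acid of the presumed biogenesis, whose carboxylate shields the ketone from a second addition; sulfonylation then traps the ring-closed lactolate tautomer as 12 (the ring-forming event), which ionises to an acyl-oxocarbenium ion and loses a CH2 proton to Et3N (known dehydration of 5-alkyl-5-hydroxybutenolides, enol-lactonisation type), giving the Z-alkene because the E-isomer would press the branched chain against the ring C–H, while the stereocentre, β to the ketone and never deprotonated, is untouched.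

**Compound list**
1 | (2E,6E)-farnesyl acetate | CC(C)=CCC/C(C)=C/CC/C(C)=C/COC(C)=O | starting material
2 | (2E,6E,10E)-12-hydroxy-3,7,11-trimethyldodeca-2,6,10-trien-1-yl acetate | OC/C(C)=C/CC/C(C)=C/CC/C(C)=C/COC(C)=O | intermediate
3 | (2E,6E,11S)-12-hydroxy-3,7,11-trimethyldodeca-2,6-dien-1-yl acetate | OC[C@@H](C)CCC/C(C)=C/CC/C(C)=C/COC(C)=O | intermediate
4 | 3-furanmethanol | OCc1ccoc1 | starting material
5 | 3-(chloromethyl)furan | ClCc1ccoc1 | intermediate
6 | furan-3-ylmethylmagnesium chloride | Cl[Mg]Cc1ccoc1 | intermediate
7 | (2S,6E,10E)-13-(furan-3-yl)-2,6,10-trimethyltrideca-6,10-dien-1-ol | OC[C@@H](C)CCC/C(C)=C/CC/C(C)=C/CCc1ccoc1 | intermediate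
8 | 3-[(3E,7E,12S)-13-bromo-4,8,12-trimethyltrideca-3,7-dien-1-yl]furan | BrC[C@@H](C)CCC/C(C)=C/CC/C(C)=C/CCc1ccoc1 | intermediate
9 | citraconic anhydride (3-methylfuran-2,5-dione) | CC1=CC(=O)OC1=O | starting material
10 | bromo[(2S,6E,10E)-13-(furan-3-yl)-2,6,10-trimethyltrideca-6,10-dien-1-yl]magnesium | Br[Mg]C[C@@H](C)CCC/C(C)=C/CC/C(C)=C/CCc1ccoc1 | intermediate
11 | bromomagnesium (2Z,6S,10E,14E)-17-(furan-3-yl)-2,6,10,14-tetramethyl-4-oxoheptadeca-2,10,14-trienoate | Br[Mg]OC(=O)/C(C)=C\C(=O)C[C@@H](C)CCC/C(C)=C/CC/C(C)=C/CCc1ccoc1 | intermediate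
12 | 2-[(2S,6E,10E)-13-(furan-3-yl)-2,6,10-trimethyltrideca-6,10-dien-1-yl]-4-methyl-5-oxo-2,5-dihydrofuran-2-yl methanesulfonate (both epimers at the ring carbon) | CC1=CC(OS(C)(=O)=O)(C[C@@H](C)CCC/C(C)=C/CC/C(C)=C/CCc2ccoc2)OC1=O | intermediate
13 | (5Z)-5-[(2S,6E,10E)-13-(furan-3-yl)-2,6,10-trimethyltrideca-6,10-dien-1-ylidene]-3-methylfuran-2(5H)-one | CC1=C/C(=C/[C@@H](C)CCC/C(C)=C/CC/C(C)=C/CCc2ccoc2)OC1=O | target

**Step count**
Total steps: 6. Longest linear sequence: 5 (steps 1, 2, 4, 5, 6).

**Three steps most likely to fail**

*Risk 1, step 6.*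
- The regiochemistry of the anhydride opening is an argued expectation, not an established result. Attack at the carbonyl next to the methyl group would give the 4-methyl isomer.
- Over-addition of 10 and the one-flask activation are further weak points.

The fallback makes the same lactol by oxidising a furan, the other biogenetic entry to such butenolides. It sets out from bromide 8 and comes back at mesylate 12. Commercial 3-methylfuran is lithiated at its favoured position next to the methyl group (n-BuLi, THF, 0 °C) to (3-methylfuran-2-yl)lithium F1. Me3SiCl then gives trimethyl(3-methylfuran-2-yl)silane F2. A second lithiation can only take the one free α-position and gives [4-methyl-5-(trimethylsilyl)furan-2-yl]lithium F3. This is alkylated with 8 (THF/DMPU, −20 °C → rt) to trimethyl{3-methyl-5-[(2S,6E,10E)-13-(furan-3-yl)-2,6,10-trimethyltrideca-6,10-dien-1-yl]furan-2-yl}silane F4. Photooxygenation follows (O2, methylene blue, visible light, CH2Cl2, −78 °C, stopped after one equivalent of O2). It should consume the trisubstituted, more electron-rich furan well before the 3-alkylfuran and the alkenes. The [4+2] adduct collapses with a silyl shift, so the silyl-bearing carbon becomes the lactone carbonyl. This places the methyl group next to C=O without regiochemical doubt. Hydrolysis gives 5-hydroxy-3-methyl-5-[(2S,6E,10E)-13-(furan-3-yl)-2,6,10-trimethyltrideca-6,10-dien-1-yl]furan-2(5H)-one F5. MsCl/Et3N converts it into 12 and on to 13.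

*Risk 2, step 2.* The enantioselectivity on a 2-methyl allylic alcohol is less well established than for geraniol-type substrates, and alkene migration at ruthenium can erode it. The fallback is a biocatalytic reduction at the aldehyde oxidation level. It sets out from 2 and comes back at 3. MnO2 (CH2Cl2, rt) gives (2E,6E,10E)-3,7,11-trimethyl-12-oxododeca-2,6,10-trien-1-yl acetate F6. An isolated ene-reductase of the old-yellow-enzyme family (OYE2, NADP+, glucose/glucose dehydrogenase, pH 7 buffer with MTBE) then adds hydride to the β-carbon and a proton to the α-carbon. This is the mode by which α-methyl enals give (S)-products, and here it gives (2E,6E,11S)-3,7,11-trimethyl-12-oxododeca-2,6-dien-1-yl acetate F7. An alcohol dehydrogenase in the same pot reduces F7 to 3 before it can epimerise.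

*Risk 3, step 4.*
- The Grignard reagent may attack the acetate carbonyl.
- SN2′ attack is possible.
- The coupling may be sluggish next to a magnesium alkoxide.

The fallback changes the order of events, so that the coupling meets a plain allylic acetate and the oxidation and hydrogenation follow it. It sets out from 1 and Grignard reagent 6 and comes back at 7. One equivalent of 6 is coupled with 1 itself (Li2CuCl4 cat., THF, −78 → 0 °C) to give 3-[(3E,7E)-4,8,12-trimethyltrideca-3,7,11-trien-1-yl]furan F8. SeO2/t-BuOOH then hydroxylates the terminal E-methyl group; a 3-alkylfuran should tolerate this oxidant. The product is (2E,6E,10E)-13-(furan-3-yl)-2,6,10-trimethyltrideca-2,6,10-trien-1-ol F9. The same Ru(OAc)2[(S)-BINAP] hydrogenation gives 7.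

**Further compounds**
F1 | step 6 | (3-methylfuran-2-yl)lithium | [Li]c1occc1C
F2 | step 6 | trimethyl(3-methylfuran-2-yl)silane | Cc1ccoc1[Si](C)(C)C
F3 | step 6 | [4-methyl-5-(trimethylsilyl)furan-2-yl]lithium | [Li]c1cc(C)c(o1)[Si](C)(C)C
F4 | step 6 | trimethyl{3-methyl-5-[(2S,6E,10E)-13-(furan-3-yl)-2,6,10-trimethyltrideca-6,10-dien-1-yl]furan-2-yl}silane | Cc1cc(C[C@@H](C)CCC/C(C)=C/CC/C(C)=C/CCc2ccoc2)oc1[Si](C)(C)C
F5 | step 6 | 5-hydroxy-3-methyl-5-[(2S,6E,10E)-13-(furan-3-yl)-2,6,10-trimethyltrideca-6,10-dien-1-yl]furan-2(5H)-one (both epimers at C5) | CC1=CC(O)(C[C@@H](C)CCC/C(C)=C/CC/C(C)=C/CCc2ccoc2)OC1=O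
F6 | step 2 | (2E,6E,10E)-3,7,11-trimethyl-12-oxododeca-2,6,10-trien-1-yl acetate | O=C/C(C)=C/CC/C(C)=C/CC/C(C)=C/COC(C)=O
F7 | step 2 | (2E,6E,11S)-3,7,11-trimethyl-12-oxododeca-2,6-dien-1-yl acetate | O=C[C@@H](C)CCC/C(C)=C/CC/C(C)=C/COC(C)=O
F8 | step 4 | 3-[(3E,7E)-4,8,12-trimethyltrideca-3,7,11-trien-1-yl]furan | CC(C)=CCC/C(C)=C/CC/C(C)=C/CCc1ccoc1
F9 | step 4 | (2E,6E,10E)-13-(furan-3-yl)-2,6,10-trimethyltrideca-2,6,10-trien-1-ol | OC/C(C)=C/CC/C(C)=C/CC/C(C)=C/CCc1ccoc1
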